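The plan turns on opening ring D at C15–C16. This cis double bond is flanked by the stereogenic carbons C14 and C17 and sits well away from the C1 lactone and from rings A to C, so it can be masked as a triple bond. Ring-closing alkyne metathesis of a diyne creates C15≡C16 and the 15-membered ring D in a single operation, leaving both neighbouring centres untouched, and syn semihydrogenation then delivers the Z alkene. The metathesis substrate is the C1 ester formed between the tricyclic amino acid (rings A to C, prop-1-ynyl on C14) and the C21 hydroxyl of a chloro-enynol whose C17 bears a silyl ether and the second prop-1-ynyl group.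

Key step: step 22

Remark on numbering: C1 is the lactone carbonyl, C2=C3 the ring C alkene, C5 the N–CH carbon, C9 the spiro carbon, C13 the ring A carbon bearing C14 (CHCH3), C17 the carbinol, C19 the C–Cl carbon, C21 the OCH2 carbon and C23 the NCH2 carbon. Ring A is the cyclopentane, ring B the piperidine, ring C the tetrahydropyridine and ring D the macrolactone.

Remark on descriptors: C14 and C17 are 14R/17S by CIP while C15/C16 are alkyne carbons and 14S/17R once C15=C16 is an alkene; the spatial arrangement does not change. Compounds 29 and 30 match the target at C5, C9, C13, C14, C17 and at the C18=C19 geometry (C17 trans to Cl).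

Step 1
Reactants: 1 2-(2-oxocyclopentyl)acetic acid (racemic); 2 (R)-2-amino-2-phenylethan-1-ol
Product: 3 tricyclic N,O-acetal lactam
Conditions: toluene, reflux, Dean–Stark
Reagents that add atoms: none
Why: Cyclodehydration of a γ-keto acid with a 1,2-amino alcohol (bicyclic lactam N,O-acetal formation) should funnel both enantiomers of 1, which interconvert through the enamine, into the isomer with phenyl cis to the C10 methylene, fixing C9 and, through the obligatory cis ring fusion, C13.

Step 2
Reactants: 3 tricyclic N,O-acetal lactam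
Product: 4 N-(2-hydroxy-1-phenylethyl) C9-allyl bicyclic lactam
Conditions: allylSiMe3, TiCl4, CH2Cl2, −78 °C → rt
Reagents that add atoms: allyltrimethylsilane, C=CC[Si](C)(C)C
Why: Hosomi–Sakurai allylation of the N-acyliminium ion opened by TiCl4 should put the allyl group (C6–C8) on C9 cis to H13, because only that face leads to the cis-fused bicyclo[3.3.0] lactam.

Step 3
Reactants: 4 N-(2-hydroxy-1-phenylethyl) C9-allyl bicyclic lactam
Product: 5 NH lactam
Conditions: Na, NH3(l), THF/EtOH, −78 °C
Reagents that add atoms: none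
Why: Dissolving-metal (Birch-type) cleavage of the benzylic C–N bond should release the NH lactam, the isolated terminal alkene and the lactam carbonyl being inert under these conditions.

Step 4
Reactants: 5 NH lactam
Product: 6 N-Boc lactam
Conditions: Boc2O, DMAP, Et3N, CH2Cl2, rt
Reagents that add atoms: di-tert-butyl dicarbonate, CC(C)(C)OC(=O)OC(=O)OC(C)(C)C
Why: DMAP-catalysed N-acylation (carbamate formation) activates the ring carbonyl for clean enolisation and for the later reductive ring opening.

Step 5
Reactants: 6 N-Boc lactam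
Product: 7 C14-methyl N-Boc lactam
Conditions: LiN(SiMe3)2, THF, −78 °C; MeI
Reagents that add atoms: iodomethane, CI
Why: Enolate alkylation in which MeI should approach C14 from the convex face of the cis-fused bicycle, away from the cyclopentane ring, placing the methyl group cis to H13 as the target requires.

Step 6
Reactants: 7 C14-methyl N-Boc lactam
Product: 9 Boc-amino terminal alkyne, via N-Boc hemiaminal 8 (not isolated)
Conditions: iBu2AlH, CH2Cl2, −78 °C; then MeOH, K2CO3, dimethyl (1-diazo-2-oxopropyl)phosphonate, 0 °C → rt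
Reagents that add atoms: dimethyl (1-diazo-2-oxopropyl)phosphonate, CC(=O)C(=[N+]=[N-])P(=O)(OC)OC
Why: Partial reduction of the N-acyl lactam stops at the hemiaminal, whose ring-opened aldehyde is trapped by the Seyferth–Gilbert reagent generated in situ (Ohira–Bestmann homologation), so C15 becomes the alkyne carbon and the nitrogen is released as NHBoc, while the low stationary concentration of the aldehyde should protect C14 from epimerisation.

Step 7
Reactants: 9 Boc-amino terminal alkyne
Product: 10 Boc-amino methyl-capped alkyne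
Conditions: n-BuLi (2.2 equiv), THF, −78 °C; MeI, → rt
Reagents that add atoms: iodomethane, CI
Why: C-alkylation of the lithium acetylide, the lithiated carbamate on the quaternary C9 being too hindered to compete for MeI.

Step 8
Reactants: 10 Boc-amino methyl-capped alkyne; 11 methyl (Z)-3-iodoprop-2-enoate
Product: 13 Boc-amino (Z)-enoate, via B-alkyl-9-BBN adduct 12 (not isolated)
Conditions: 9-BBN, THF, rt; then 11, PdCl2(dppf), AsPh3, Cs2CO3, DMF/H2O, rt
Reagents that add atoms: none
Why: 9-BBN hydroborates a monosubstituted alkene far faster than a hindered internal alkyne, and the B-alkyl Suzuki–Miyaura coupling joins C6 to C5 with retention of the Z geometry of the iodoacrylate.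

Step 9
Reactants: 13 Boc-amino (Z)-enoate
Product: 15 spiro-piperidine methyl ester (rings A and B), via free amine 14 (not isolated)
Conditions: TFA, CH2Cl2, 0 °C → rt; then aq. K2CO3
Reagents that add atoms: none
Why: Carbamate acidolysis followed by intramolecular aza-Michael addition (6-exo-trig) closes ring B, and C5 should be set under chair control with the CH2CO2Me arm equatorial and the branched C13 (not C10) equatorial at C9, which places C4 cis to C13.

Step 10
Reactants: 15 spiro-piperidine methyl ester
Product: 16 β-keto tert-butyl ester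
Conditions: tBuOAc, LiN(SiMe3)2, THF, −78 → −40 °C
Reagents that add atoms: tert-butyl acetate, CC(=O)OC(C)(C)C
Why: Crossed Claisen condensation of the lithium enolate of tert-butyl acetate with the methyl ester installs C2 and C1, the bulky ester suppressing self-condensation and the hindered N–H being left alone.

Step 11
Reactants: 16 β-keto tert-butyl ester
Product: 17 tricyclic β-keto ester (rings A, B and C)
Conditions: aq. CH2O, EtOH, rt
Reagents that add atoms: formaldehyde, C=O
Why: Intramolecular Mannich reaction in which the iminium ion from the secondary amine and formaldehyde is captured by the β-keto ester enol at C2 (6-endo-trig), closing ring C through C23.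

Step 12
Reactants: 17 tricyclic β-keto ester
Product: 18 β-hydroxy ester (mixture at C2 and C3)
Conditions: NaBH4, MeOH, 0 °C
Reagents that add atoms: none
Why: Borohydride reduction of the C3 ketone, whose stereochemical outcome is irrelevant because both new centres are destroyed in the next step.

Step 13
Reactants: 18 β-hydroxy ester
Product: 20 tricyclic tert-butyl enoate, via mesylate 19 (not isolated)
Conditions: MsCl, Et3N, CH2Cl2, 0 °C; then DBU, rt
Reagents that add atoms: none
Why: Mesylation and E1cB elimination through the acidic C2–H should give the conjugated C2=C3 ester from every diastereomer of 18.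

Step 14
Reactants: 20 tricyclic tert-butyl enoate
Product: 21 tricyclic amino acid
Conditions: TFA, CH2Cl2, rt; aq. NaHCO3 to pH 7
Reagents that add atoms: none
Why: Acidolysis of the tert-butyl ester with loss of isobutene, to which the alkyne, the enoate and the amine are inert.

Step 15
Reactants: 22 but-3-yn-1-ol
Product: 23 but-3-yn-1-yl acetate
Conditions: Ac2O, Et3N, DMAP (cat.), CH2Cl2, 0 °C → rt
Reagents that add atoms: acetic anhydride, CC(=O)OC(C)=O
Why: Acetylation masks the C21 hydroxyl with a group that survives electrophilic halogen, palladium carbonylation and borane reduction and is later removed without touching a silyl ether.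

Step 16
Reactants: 23 but-3-yn-1-yl acetate
Product: 24 (E)-3-chloro-4-iodobut-3-en-1-yl acetate
Conditions: ICl, Et4NCl, CH2Cl2, −78 → 0 °C
Reagents that add atoms: iodine monochloride, ClI
Why: Anti iodochlorination (iodonium formation, chloride opening at the internal carbon) should give the E chloroiodoalkene with iodine cis to the CH2CH2OAc chain, which is the geometry that later places C17 trans to chlorine.

Step 17
Reactants: 24 (E)-3-chloro-4-iodobut-3-en-1-yl acetate
Product: 25 (E)-3-chloro-5-oxooct-3-en-6-yn-1-yl acetate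
Conditions: Bu3SnC≡CMe, CO (3 atm), PdCl2(PPh3)2 (5 mol%), THF, 50 °C
Reagents that add atoms: carbon monoxide, [C-]#[O+]; tributyl(prop-1-yn-1-yl)stannane, CC#C[Sn](CCCC)(CCCC)CCCC
Why: Carbonylative Stille coupling: oxidative addition at C–I in preference to C–Cl, CO insertion and alkynyl transfer should give the cross-conjugated ynenone (C17 carbonyl) with retention of alkene geometry under neutral conditions.

Step 18
Reactants: 25 (E)-3-chloro-5-oxooct-3-en-6-yn-1-yl acetate
Product: 26 (3E,5S)-3-chloro-5-hydroxyoct-3-en-6-yn-1-yl acetate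
Conditions: (S)-Me-CBS (0.5 equiv), catecholborane, toluene, −78 °C
Reagents that add atoms: none
Why: Corey–Bakshi–Shibata reduction in which the β,β-disubstituted chloroalkenyl group acts as the large and the slim propynyl group as the small substituent, so the (S)-oxazaborolidine should deliver hydride to the face that gives the S carbinol (C17).

Step 19
Reactants: 26 (3E,5S)-3-chloro-5-hydroxyoct-3-en-6-yn-1-yl acetate
Product: 27 (3E,5S)-5-(tert-butyldimethylsilyloxy)-3-chlorooct-3-en-6-yn-1-yl acetate
Conditions: TBSCl, imidazole, DMF, rt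
Reagents that add atoms: tert-butyldimethylsilyl chloride, CC(C)(C)[Si](C)(C)Cl
Why: Silylation of the secondary propargylic alcohol gives the ether that the molybdenum alkylidyne tolerates.

Step 20
Reactants: 27 (3E,5S)-5-(tert-butyldimethylsilyloxy)-3-chlorooct-3-en-6-yn-1-yl acetate
Product: 28 (3E,5S)-5-(tert-butyldimethylsilyloxy)-3-chlorooct-3-en-6-yn-1-ol
Conditions: K2CO3 (cat.), MeOH, 0 °C
Reagents that add atoms: none
Why: Base-catalysed transesterification removes the acetate and leaves the TBS ether, the chloroalkene and the alkyne untouched.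

Step 21
Reactants: 21 tricyclic amino acid; 28 (3E,5S)-5-(tert-butyldimethylsilyloxy)-3-chlorooct-3-en-6-yn-1-ol
Product: 29 bis(prop-1-ynyl) ester (metathesis precursor)
Conditions: EDC·HCl, DMAP, iPr2NEt, CH2Cl2, rt
Reagents that add atoms: none
Why: Steglich esterification of the conjugated acid with an unhindered primary alcohol forms the C1–O–C21 bond without disturbing any stereocentre.

Step 22
Reactants: 29 bis(prop-1-ynyl) ester
Product: 30 15-membered cycloalkyne, C17 TBS ether
Conditions: Mo(≡CC6H4OMe-4)(OSiPh3)3 (20 mol%), 5 Å molecular sieves, toluene (2 mM), rt → 60 °C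
Reagents that add atoms: none
Why: The molybdenum alkylidyne adds to one propynyl group in a [2+2] cycloaddition to a metallacyclobutadiene, cycloreverts to a substrate-bound alkylidyne and repeats the sequence on the second alkyne to release the C15≡C16 cycloalkyne, while but-2-yne is trapped by the molecular sieves and drives the equilibrium. The closest known reaction type is ring-closing alkyne metathesis of methyl-capped diynes to macrocyclic cycloalkynes with molybdenum alkylidyne triarylsilanolate catalysts. Ring D closes as a 15-membered ring by intramolecular metathesis between the alkyne termini on C14 and C17, a macrocyclisation favoured by high dilution and by the rigid ring A to C core, which holds C13 and C23 in neighbouring equatorial positions on ring B. No stereocentre is formed, and C14 and C17 are sp3 spectators that cannot epimerise under these neutral conditions. The step needs alkyne-over-alkene chemoselectivity and tolerance of polar groups: the alkylidyne does not engage the C2=C3 enoate or the C18=C19 chloroalkene, the C17 oxygen is silylated, and the tertiary amine, flanked by the quaternary C9 and by C5, is a poor ligand for molybdenum.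

Step 23
Reactants: 30 15-membered cycloalkyne
Product: 31 (15Z)-macrolactone TBS ether
Conditions: H2 (1 atm), Pd/CaCO3 poisoned with Pb(OAc)2, quinoline, EtOAc, rt
Reagents that add atoms: none
Why: Lindlar-type semihydrogenation delivers both hydrogens to the same face of the alkyne on the poisoned palladium surface, giving the Z C15=C16 alkene and sparing the chloroalkene and the enoate.

Step 24
Reactants: 31 (15Z)-macrolactone TBS ether
Product: 32 target CNP0129639.4
Conditions: HF·pyridine, pyridine, THF, 0 °C → rt; aq. NaHCO3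
Reagents that add atoms: none
Why: Buffered fluoride desilylation frees the C17 alcohol under conditions mild enough for the bis-allylic carbinol and the lactone.

Compound list

1 | 2-(2-oxocyclopentyl)acetic acid (racemic) | O=C(O)CC1CCCC1=O | starting material
2 | (R)-2-amino-2-phenylethan-1-ol | N[C@@H](CO)c1ccccc1 | starting material
3 | tricyclic N,O-acetal lactam (cyclopentane, pyrrolidinone and oxazolidine sharing C9; phenyl cis to the C10 methylene, oxygen cis to H13) | O=C1C[C@H]2CCC[C@]23OC[C@@H](c4ccccc4)N13 | intermediate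
4 | (3aR,6aS)-1-[(1R)-2-hydroxy-1-phenylethyl]-6a-(prop-2-en-1-yl)hexahydrocyclopenta[b]pyrrol-2(1H)-one | O=C1C[C@H]2CCC[C@@]2(CC=C)N1[C@@H](CO)c1ccccc1 | intermediate
5 | (3aR,6aS)-6a-(prop-2-en-1-yl)hexahydrocyclopenta[b]pyrrol-2(1H)-one | O=C1C[C@H]2CCC[C@@]2(CC=C)N1 | intermediate
6 | tert-butyl (3aR,6aS)-2-oxo-6a-(prop-2-en-1-yl)hexahydrocyclopenta[b]pyrrole-1(2H)-carboxylate | O=C1C[C@H]2CCC[C@@]2(CC=C)N1C(=O)OC(C)(C)C | intermediate
7 | tert-butyl (3R,3aR,6aS)-3-methyl-2-oxo-6a-(prop-2-en-1-yl)hexahydrocyclopenta[b]pyrrole-1(2H)-carboxylate | O=C1[C@H](C)[C@H]2CCC[C@@]2(CC=C)N1C(=O)OC(C)(C)C | intermediate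
8 | tert-butyl (3R,3aR,6aS)-2-hydroxy-3-methyl-6a-(prop-2-en-1-yl)hexahydrocyclopenta[b]pyrrole-1(2H)-carboxylate (both C2 epimers) | OC1[C@H](C)[C@H]2CCC[C@@]2(CC=C)N1C(=O)OC(C)(C)C | intermediate
9 | tert-butyl N-[(1S,2R)-2-[(2R)-but-3-yn-2-yl]-1-(prop-2-en-1-yl)cyclopentyl]carbamate | C#C[C@H](C)[C@H]1CCC[C@@]1(CC=C)NC(=O)OC(C)(C)C | intermediate
10 | tert-butyl N-[(1S,2R)-2-[(2R)-pent-3-yn-2-yl]-1-(prop-2-en-1-yl)cyclopentyl]carbamate | CC#C[C@H](C)[C@H]1CCC[C@@]1(CC=C)NC(=O)OC(C)(C)C | intermediate
11 | methyl (Z)-3-iodoprop-2-enoate | COC(=O)/C=C\I | starting material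
12 | B-alkyl-9-BBN adduct of 10 (boron on the terminal allyl carbon C6) | CC#C[C@H](C)[C@H]1CCC[C@@]1(CCCB1C2CCCC1CCC2)NC(=O)OC(C)(C)C | intermediate
13 | methyl (Z)-6-[1-(tert-butoxycarbonylamino)-2-[(2R)-pent-3-yn-2-yl]cyclopentyl]hex-2-enoate (ring centres as in 10) | CC#C[C@H](C)[C@H]1CCC[C@@]1(CCC/C=C\C(=O)OC)NC(=O)OC(C)(C)C | intermediate
14 | methyl (Z)-6-[1-amino-2-[(2R)-pent-3-yn-2-yl]cyclopentyl]hex-2-enoate (ring centres as in 10) | CC#C[C@H](C)[C@H]1CCC[C@]1(N)CCC/C=C\C(=O)OC | intermediate
15 | (5R,9S,13R,14R) 6-azaspiro[4.5]decane with CH2CO2Me on C5 and pent-3-yn-2-yl on C13 (C4 cis to C13 across ring B) | CC#C[C@H](C)[C@H]1CCC[C@]12CCC[C@H](CC(=O)OC)N2 | intermediate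
16 | tert-butyl 3-oxobutanoate chain on C5 of the spiro-piperidine (5R,9S,13R,14R) | CC#C[C@H](C)[C@H]1CCC[C@]12CCC[C@H](CC(=O)CC(=O)OC(C)(C)C)N2 | intermediate
17 | tricyclic β-keto tert-butyl ester, C3 ketone, C2 unassigned (5R,9S,13R,14R) | CC#C[C@H](C)[C@H]1CCC[C@]12CCC[C@@H]3CC(=O)C(C(=O)OC(C)(C)C)CN32 | intermediate
18 | tricyclic β-hydroxy tert-butyl ester, C2 and C3 unassigned | CC#C[C@H](C)[C@H]1CCC[C@]12CCC[C@@H]3CC(O)C(C(=O)OC(C)(C)C)CN32 | intermediate
19 | C3 methanesulfonate of 18 | CC#C[C@H](C)[C@H]1CCC[C@]12CCC[C@@H]3CC(OS(C)(=O)=O)C(C(=O)OC(C)(C)C)CN32 | intermediate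
20 | tricyclic tert-butyl enoate (C2=C3) with (2R)-pent-3-yn-2-yl on C13 (5R,9S,13R,14R) | CC#C[C@H](C)[C@H]1CCC[C@]12CCC[C@@H]3CC=C(C(=O)OC(C)(C)C)CN32 | intermediate
21 | tricyclic amino acid (C1 acid, C2=C3; 5R,9S,13R,14R) | CC#C[C@H](C)[C@H]1CCC[C@]12CCC[C@@H]3CC=C(C(=O)O)CN32 | intermediate
22 | but-3-yn-1-ol | C#CCCO | starting material
23 | but-3-yn-1-yl acetate | C#CCCOC(C)=O | intermediate
24 | (E)-3-chloro-4-iodobut-3-en-1-yl acetate | CC(=O)OCC/C(Cl)=C\I | intermediate
25 | (E)-3-chloro-5-oxooct-3-en-6-yn-1-yl acetate | CC#CC(=O)/C=C(/Cl)CCOC(C)=O | intermediate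
26 | (3E,5S)-3-chloro-5-hydroxyoct-3-en-6-yn-1-yl acetate | CC#C[C@@H](O)/C=C(/Cl)CCOC(C)=O | intermediate
27 | (3E,5S)-5-[(tert-butyldimethylsilyl)oxy]-3-chlorooct-3-en-6-yn-1-yl acetate | CC#C[C@@H](O[Si](C)(C)C(C)(C)C)/C=C(/Cl)CCOC(C)=O | intermediate
28 | (3E,5S)-5-[(tert-butyldimethylsilyl)oxy]-3-chlorooct-3-en-6-yn-1-ol | CC#C[C@@H](O[Si](C)(C)C(C)(C)C)/C=C(/Cl)CCO | intermediate
29 | ester of acid 21 with alcohol 28: tricyclic bis(prop-1-ynyl) ester, C17 TBS ether (5R,9S,13R,14R,17S,18E) | CC#C[C@@H](O[Si](C)(C)C(C)(C)C)/C=C(/Cl)CCOC(=O)C1=CC[C@H]2CCC[C@]3(CCC[C@@H]3[C@@H](C)C#CC)N2C1 | intermediate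
30 | 15-membered cycloalkyne lactone (C15≡C16), C17 TBS ether (5R,9S,13R,14R,17S,18E) | C[C@H]1C#C[C@@H](O[Si](C)(C)C(C)(C)C)/C=C(/Cl)CCOC(=O)C2=CC[C@H]3CCC[C@]4(CCC[C@H]14)N3C2 | intermediate
31 | (15Z,18E)-macrolactone, C17 TBS ether (5R,9S,13R,14S,17R) | C[C@H]1/C=C\[C@@H](O[Si](C)(C)C(C)(C)C)/C=C(/Cl)CCOC(=O)C2=CC[C@H]3CCC[C@]4(CCC[C@H]14)N3C2 | intermediate
32 | CNP0129639.4, (5R,9S,13R,14S,17R,15Z,18E)-macrolactone with free C17 hydroxyl | C[C@H]1/C=C\[C@@H](O)/C=C(/Cl)CCOC(=O)C2=CC[C@H]3CCC[C@]4(CCC[C@H]14)N3C2 | target

Total step count: 24. Longest linear sequence: 18 steps (steps 1 to 14, then 21 to 24); the fragment branch (steps 15 to 20) joins at step 21.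

Steps most likely to fail

Step 22. Intermolecular metathesis may outrun closure of ring D and give oligomers, or turnover may stall at the two α-branched alkynes. The fallback forms C15≡C16 intermolecularly and closes ring D at the ester instead. It sets out from tert-butyl ester 20 and acetate 27 (in excess): alkyne cross-metathesis with Mo(≡CC6H4OMe-4)(OSiPh3)3 and 5 Å molecular sieves in toluene should give the cross-coupled diyne ester F1. K2CO3 in MeOH then removes the acetate to give the hydroxy tert-butyl ester F2. Me3SiOTf with 2,6-lutidine, followed by aqueous work-up, cleaves the tert-butyl ester while the TBS ether stays, giving the seco acid F3. Yamaguchi macrolactonisation (2,4,6-trichlorobenzoyl chloride, Et3N, then DMAP, toluene, high dilution) forms the C1–O bond and rejoins the route at cycloalkyne 30.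

Step 17. The alkynyl group may transfer to palladium before CO inserts, giving direct coupling to the enyne, or reaction at the C–I bond may be sluggish. The fallback sets out from 24: reductive carbonylation (Pd(PPh3)4, CO, Bu3SnH added slowly, THF, 50 °C) should give the β-chloro enal F4 with the alkene geometry retained. MeC≡CMgBr in THF at −78 °C adds to the aldehyde faster than to the acetate and gives the racemic carbinol F5. Oxidation with MnO2 in CH2Cl2 rejoins the route at ynenone 25.

Step 6. C14 may epimerise through the ring-opened α-methyl aldehyde in basic methanol, or the hemiaminal may open too slowly for the homologation to go to completion. The fallback avoids any aldehyde and sets out from 7: EtMgBr in THF at −78 °C opens the N-Boc lactam to the ethyl ketone F6, whose ethyl group supplies C16 and its methyl cap. KN(SiMe3)2 (2.2 equiv) and PhNTf2 at −78 °C enolise on the less hindered CH2 side and give the (Z)-enol triflate F7. Anti elimination with LiN(iPr)2 at −78 °C then gives methyl alkyne 10, where the route is rejoined; steps 6 and 7 are replaced.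

Further compounds

F1 | step 22 | cross-metathesis product: tricyclic tert-butyl enoate joined through C15≡C16 to the C17 TBS ether, C21 acetate fragment | C[C@@H](C#C[C@@H](O[Si](C)(C)C(C)(C)C)/C=C(/Cl)CCOC(C)=O)[C@H]1CCC[C@]12CCC[C@@H]3CC=C(C(=O)OC(C)(C)C)CN32
F2 | step 22 | hydroxy tert-butyl ester (C21 OH free) | C[C@@H](C#C[C@@H](O[Si](C)(C)C(C)(C)C)/C=C(/Cl)CCO)[C@H]1CCC[C@]12CCC[C@@H]3CC=C(C(=O)OC(C)(C)C)CN32
F3 | step 22 | seco acid (C1 acid, C21 OH, C15≡C16, C17 TBS ether) | C[C@@H](C#C[C@@H](O[Si](C)(C)C(C)(C)C)/C=C(/Cl)CCO)[C@H]1CCC[C@]12CCC[C@@H]3CC=C(C(=O)O)CN32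
F4 | step 17 | (E)-3-chloro-5-oxopent-3-en-1-yl acetate | O=C/C=C(/Cl)CCOC(C)=O
F5 | step 17 | (E)-3-chloro-5-hydroxyoct-3-en-6-yn-1-yl acetate (racemic) | CC#CC(O)/C=C(/Cl)CCOC(C)=O
F6 | step 6 | tert-butyl N-[(1S,2R)-2-[(2R)-3-oxopentan-2-yl]-1-(prop-2-en-1-yl)cyclopentyl]carbamate | CCC(=O)[C@H](C)[C@H]1CCC[C@@]1(CC=C)NC(=O)OC(C)(C)C
F7 | step 6 | (Z)-enol triflate of F6 (triflate on C15, methyl cis to the triflate oxygen) | C/C=C(\OS(=O)(=O)C(F)(F)F)[C@H](C)[C@H]1CCC[C@@]1(CC=C)NC(=O)OC(C)(C)C
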